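**Retrosynthetic overview**
- Ring C is closed last: O1–C2 by 6-endo oxa-Michael addition of the C8a phenoxide to an aryl ynone. The ynone comes from a C4a aldehyde and the ring B alkyne 20, and C5–O is held as a benzyl ether so that only O1 can close.
- The strategy rests on ring A (C4a, C5, C6, C7, C8, C8a), a phloroglucinol ring: oxygens on C5, C7 and C8a alternate with C4a–H, C8–H and C6, which carries ring D between C5–O and C7–O. A vinylketene and an ynol ether assemble exactly this pattern, so ring A is made by benzannulation of cyclobutenone 12 with siloxyacetylene 10 (new bonds C4a–C5, C8–C8a, C5–C6).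
- Cyclobutenone 12 comes from the arylketene of arylacetic acid 4 and the same alkyne 10 by [2+2]; acid 4 comes from bromide 1 by zinc enolate cross-coupling, so the C6–ring D bond is carried in from 4.
- Ring order: D (bought), four-membered ring, A, C; ring B arrives with the alkyne.

Key step: step 6

Assumption: ethyl formate is taken to behave in the ester-to-ynolate homologation as the higher esters do; flavone numbering (O1 to C8a) is used for rings A and C, ring D is the benzoate ring and ring B the 4-hydroxyphenyl ring.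

**Route**

Step 1
Reactants: 1 methyl 3-bromo-4-methoxybenzoate; 2 (2-tert-butoxy-2-oxoethyl)zinc bromide (commercial solution)
Product: 3 methyl 3-(2-tert-butoxy-2-oxoethyl)-4-methoxybenzoate
Conditions: 2 (1.5 equiv), Pd2(dba)3 (cat.), XPhos (cat.), THF, 65 °C
Reagents that add atoms: none
Why: Negishi-type α-arylation of a Reformatsky zinc enolate with an aryl bromide; the zinc reagent should leave the methyl ester untouched.

Step 2
Reactants: 3 methyl 3-(2-tert-butoxy-2-oxoethyl)-4-methoxybenzoate
Product: 4 2-[2-methoxy-5-(methoxycarbonyl)phenyl]acetic acid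
Conditions: CF3CO2H, CH2Cl2, rt
Reagents that add atoms: none
Why: Acidolysis of the tert-butyl ester by loss of isobutene should spare the methyl ester and the aryl methyl ether.

Step 3
Reactants: 4 2-[2-methoxy-5-(methoxycarbonyl)phenyl]acetic acid
Product: 5 methyl 3-(2-chloro-2-oxoethyl)-4-methoxybenzoate
Conditions: (COCl)2, DMF (cat.), CH2Cl2, 0 °C → rt; concentrate, use crude
Reagents that add atoms: oxalyl chloride, O=C(Cl)C(=O)Cl
Why: Standard acid chloride formation through the Vilsmeier-type chloroiminium activator.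

Step 4
Reactants: 6 ethyl formate; 7 triisopropylsilyl trifluoromethanesulfonate
Product: 10 (triisopropylsiloxy)acetylene, via lithium 2,2-dibromoethenolate 8 (not isolated), via lithium ethynolate 9 (not isolated)
Conditions: CH2Br2, LiTMP (lithium 2,2,6,6-tetramethylpiperidide), THF, −78 °C; LiN(SiMe3)2, then n-BuLi, −78 °C → rt; 7, −78 °C → rt; distil
Reagents that add atoms: dibromomethane, BrCBr
Why: Kowalski ester-to-ynolate homologation, in which LiCHBr2 adds to the formate, dibromoenolate 8 undergoes Br–Li exchange and a Fritsch–Buttenberg–Wiechell-type carbenoid rearrangement to ynolate 9, and the hard, bulky silyl triflate silylates on oxygen.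

Step 5
Reactants: 5 methyl 3-(2-chloro-2-oxoethyl)-4-methoxybenzoate; 10 (triisopropylsiloxy)acetylene
Product: 12 methyl 4-methoxy-3-[4-oxo-2-(triisopropylsiloxy)cyclobut-2-en-1-yl]benzoate (racemic), via arylketene 11 (not isolated)
Conditions: 10 (1.3 equiv), Et3N, CH2Cl2, 0 °C → rt, slow addition of 5
Reagents that add atoms: none
Why: Dehydrochlorination gives arylketene 11, which undergoes the polar ketene–ynol ether [2+2] cycloaddition (alkyne CH carbon to the ketene carbonyl carbon, siloxy carbon to the aryl-bearing carbon); the ring stereocenter forms racemic and is lost in step 6.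

Step 6
Reactants: 12 methyl 4-methoxy-3-[4-oxo-2-(triisopropylsiloxy)cyclobut-2-en-1-yl]benzoate; 10 (triisopropylsiloxy)acetylene
Product: 17 methyl 3-[2-hydroxy-4,6-bis(triisopropylsiloxy)phenyl]-4-methoxybenzoate, via vinylketene 13 (not isolated), via 4-vinylcyclobutenone 14 (not isolated), via dienylketene 15 (not isolated), via cyclohexa-2,4-dienone 16 (not isolated)
Conditions: 10 (2.5 equiv), toluene (about 1 M), 80 °C then 110 °C, sealed tube, argon
Reagents that add atoms: none
Why: Thermal four-electron conrotatory opening of 12 with the aryl group turning outward gives vinylketene 13; its electrophilic ketene carbon (future C5) is attacked by the nucleophilic CH terminus of ynol ether 10 (future C4a), and the siloxy carbon (future C8a) closes onto the ketene α-carbon (future C8) in a stepwise polar [2+2] to give 14. Four-electron opening of 14 gives dienylketene 15, which closes ring A by six-electron disrotatory electrocyclization between C5 and the aryl-bearing C6, and enolization of 16 gives the phenol. This is the Danheiser benzannulation in its siloxyalkyne variant, known for 3-siloxycyclobutenones. No stereocenter remains, since the sp3 carbons of 12, 14 and 16 all end as aromatic carbons. The regiochemistry needed (free C5–OH, silyl ethers on C7 and C8a, ring D on C6) follows from the polarity match of ketene and ynol ether. The chemoselectivity needed is capture of 13 by 10 before the minor aryl-inward rotamer closes onto ring D to a naphthol; the outward preference of the aryl group, the excess of the very nucleophilic 10 and the high concentration should secure it.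

Step 7
Reactants: 17 methyl 3-[2-hydroxy-4,6-bis(triisopropylsiloxy)phenyl]-4-methoxybenzoate
Product: 18 methyl 3-[3-formyl-2-hydroxy-4,6-bis(triisopropylsiloxy)phenyl]-4-methoxybenzoate
Conditions: MgCl2, Et3N, (CH2O)n, MeCN, reflux
Reagents that add atoms: paraformaldehyde (as formaldehyde), C=O
Why: Casnati–Skattebøl ortho-formylation, in which the magnesium phenoxide delivers formaldehyde to C4a, the only free carbon ortho to the C5 hydroxyl, and a second formaldehyde accepts hydride to give the aldehyde.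

Step 8
Reactants: 18 methyl 3-[3-formyl-2-hydroxy-4,6-bis(triisopropylsiloxy)phenyl]-4-methoxybenzoate
Product: 19 methyl 3-[2-(benzyloxy)-3-formyl-4,6-bis(triisopropylsiloxy)phenyl]-4-methoxybenzoate
Conditions: BnOH, PPh3, DIAD, THF, 0 °C → rt
Reagents that add atoms: benzyl alcohol, OCc1ccccc1
Why: Mitsunobu etherification of the acidic salicylaldehyde-type phenol under neutral conditions, which should leave the aryl silyl ethers in place.

Step 9
Reactants: 19 methyl 3-[2-(benzyloxy)-3-formyl-4,6-bis(triisopropylsiloxy)phenyl]-4-methoxybenzoate; 20 1-(benzyloxy)-4-ethynylbenzene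
Product: 22 methyl 3-[2-(benzyloxy)-3-{3-[4-(benzyloxy)phenyl]-1-hydroxyprop-2-yn-1-yl}-4,6-bis(triisopropylsiloxy)phenyl]-4-methoxybenzoate (racemic), via lithium acetylide 21 (not isolated)
Conditions: 20, n-BuLi, THF, −78 °C; then 19, −78 → −40 °C; aq NH4Cl
Reagents that add atoms: none
Why: 1,2-addition of a lithium acetylide to the aldehyde, far faster than attack on the methyl ester at low temperature; the carbinol center forms racemic and is removed in step 10.

Step 10
Reactants: 22 methyl 3-[2-(benzyloxy)-3-{3-[4-(benzyloxy)phenyl]-1-hydroxyprop-2-yn-1-yl}-4,6-bis(triisopropylsiloxy)phenyl]-4-methoxybenzoate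
Product: 23 methyl 3-[2-(benzyloxy)-3-{3-[4-(benzyloxy)phenyl]prop-2-ynoyl}-4,6-bis(triisopropylsiloxy)phenyl]-4-methoxybenzoate
Conditions: MnO2 (excess), CH2Cl2, rt
Reagents that add atoms: none
Why: MnO2 oxidation of an alcohol that is both benzylic and propargylic gives the ynone without touching the silyl or benzyl ethers.

Step 11
Reactants: 23 methyl 3-[2-(benzyloxy)-3-{3-[4-(benzyloxy)phenyl]prop-2-ynoyl}-4,6-bis(triisopropylsiloxy)phenyl]-4-methoxybenzoate
Product: 25 methyl 3-{5-(benzyloxy)-2-[4-(benzyloxy)phenyl]-7-hydroxy-4-oxo-4H-chromen-6-yl}-4-methoxybenzoate, via desilylated ynone 24 (not isolated)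
Conditions: KF, 18-crown-6, dry DMF, rt → 40 °C; dilute aq HCl work-up
Reagents that add atoms: none
Why: Fluoride cleaves both aryl silyl ethers and the C8a phenoxide closes ring C by 6-endo-dig oxa-Michael addition to the ynone, which aprotic conditions favor over 5-exo closure; the benzyl ether on C5–O leaves O1 as the only oxygen able to close.

Step 12
Reactants: 25 methyl 3-{5-(benzyloxy)-2-[4-(benzyloxy)phenyl]-7-hydroxy-4-oxo-4H-chromen-6-yl}-4-methoxybenzoate
Product: 26 methyl 3-[5,7-dihydroxy-2-(4-hydroxyphenyl)-4-oxo-4H-chromen-6-yl]-4-methoxybenzoate (CNP0261185.0)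
Conditions: H2 (1 atm), Pd/C, EtOAc–MeOH, rt
Reagents that add atoms: none
Why: Hydrogenolysis of the two benzyl aryl ethers, under which the flavone C2–C3 double bond, the methyl ester and the methyl ether should persist.

**Compound list**
1 | methyl 3-bromo-4-methoxybenzoate | COC(=O)c1ccc(OC)c(Br)c1 | starting material
2 | (2-tert-butoxy-2-oxoethyl)zinc bromide | CC(C)(C)OC(=O)C[Zn]Br | starting material
3 | methyl 3-(2-tert-butoxy-2-oxoethyl)-4-methoxybenzoate | COC(=O)c1ccc(OC)c(CC(=O)OC(C)(C)C)c1 | intermediate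
4 | 2-[2-methoxy-5-(methoxycarbonyl)phenyl]acetic acid | COC(=O)c1ccc(OC)c(CC(=O)O)c1 | intermediate
5 | methyl 3-(2-chloro-2-oxoethyl)-4-methoxybenzoate | COC(=O)c1ccc(OC)c(CC(=O)Cl)c1 | intermediate
6 | ethyl formate | CCOC=O | starting material
7 | triisopropylsilyl trifluoromethanesulfonate | CC(C)[Si](C(C)C)(C(C)C)OS(=O)(=O)C(F)(F)F | starting material
8 | lithium 2,2-dibromoethenolate | [Li]OC=C(Br)Br | intermediate
9 | lithium ethynolate | [Li]OC#C | intermediate
10 | (triisopropylsiloxy)acetylene | C#CO[Si](C(C)C)(C(C)C)C(C)C | intermediate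
11 | methyl 4-methoxy-3-(2-oxoethenyl)benzoate (arylketene) | COC(=O)c1ccc(OC)c(C=C=O)c1 | intermediate
12 | methyl 4-methoxy-3-[4-oxo-2-(triisopropylsiloxy)cyclobut-2-en-1-yl]benzoate (racemic) | COC(=O)c1ccc(OC)c(C2C(=O)C=C2O[Si](C(C)C)(C(C)C)C(C)C)c1 | intermediate
13 | methyl 4-methoxy-3-[(1Z)-4-oxo-2-(triisopropylsiloxy)buta-1,3-dien-1-yl]benzoate (vinylketene) | COC(=O)c1ccc(OC)c(/C=C(\O[Si](C(C)C)(C(C)C)C(C)C)C=C=O)c1 | intermediate
14 | methyl 4-methoxy-3-{(Z)-2-[4-oxo-2-(triisopropylsiloxy)cyclobut-2-en-1-yl]-2-(triisopropylsiloxy)ethenyl}benzoate (racemic) | COC(=O)c1ccc(OC)c(/C=C(\O[Si](C(C)C)(C(C)C)C(C)C)C2C(=O)C=C2O[Si](C(C)C)(C(C)C)C(C)C)c1 | intermediate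
15 | methyl 4-methoxy-3-[(1Z,3E)-6-oxo-2,4-bis(triisopropylsiloxy)hexa-1,3,5-trien-1-yl]benzoate (dienylketene) | COC(=O)c1ccc(OC)c(/C=C(\O[Si](C(C)C)(C(C)C)C(C)C)/C=C(/O[Si](C(C)C)(C(C)C)C(C)C)\C=C=O)c1 | intermediate
16 | methyl 4-methoxy-3-[2-oxo-4,6-bis(triisopropylsiloxy)cyclohexa-3,5-dien-1-yl]benzoate (racemic) | COC(=O)c1ccc(OC)c(C2C(=O)C=C(O[Si](C(C)C)(C(C)C)C(C)C)C=C2O[Si](C(C)C)(C(C)C)C(C)C)c1 | intermediate
17 | methyl 3-[2-hydroxy-4,6-bis(triisopropylsiloxy)phenyl]-4-methoxybenzoate | COC(=O)c1ccc(OC)c(-c2c(O)cc(O[Si](C(C)C)(C(C)C)C(C)C)cc2O[Si](C(C)C)(C(C)C)C(C)C)c1 | intermediate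
18 | methyl 3-[3-formyl-2-hydroxy-4,6-bis(triisopropylsiloxy)phenyl]-4-methoxybenzoate | COC(=O)c1ccc(OC)c(-c2c(O)c(C=O)c(O[Si](C(C)C)(C(C)C)C(C)C)cc2O[Si](C(C)C)(C(C)C)C(C)C)c1 | intermediate
19 | methyl 3-[2-(benzyloxy)-3-formyl-4,6-bis(triisopropylsiloxy)phenyl]-4-methoxybenzoate | COC(=O)c1ccc(OC)c(-c2c(OCc3ccccc3)c(C=O)c(O[Si](C(C)C)(C(C)C)C(C)C)cc2O[Si](C(C)C)(C(C)C)C(C)C)c1 | intermediate
20 | 1-(benzyloxy)-4-ethynylbenzene | C#Cc1ccc(OCc2ccccc2)cc1 | starting material
21 | {[4-(benzyloxy)phenyl]ethynyl}lithium | [Li]C#Cc1ccc(OCc2ccccc2)cc1 | intermediate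
22 | methyl 3-[2-(benzyloxy)-3-{3-[4-(benzyloxy)phenyl]-1-hydroxyprop-2-yn-1-yl}-4,6-bis(triisopropylsiloxy)phenyl]-4-methoxybenzoate (racemic) | COC(=O)c1ccc(OC)c(-c2c(OCc3ccccc3)c(C(O)C#Cc3ccc(OCc4ccccc4)cc3)c(O[Si](C(C)C)(C(C)C)C(C)C)cc2O[Si](C(C)C)(C(C)C)C(C)C)c1 | intermediate
23 | methyl 3-[2-(benzyloxy)-3-{3-[4-(benzyloxy)phenyl]prop-2-ynoyl}-4,6-bis(triisopropylsiloxy)phenyl]-4-methoxybenzoate | COC(=O)c1ccc(OC)c(-c2c(OCc3ccccc3)c(C(=O)C#Cc3ccc(OCc4ccccc4)cc3)c(O[Si](C(C)C)(C(C)C)C(C)C)cc2O[Si](C(C)C)(C(C)C)C(C)C)c1 | intermediate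
24 | methyl 3-[2-(benzyloxy)-3-{3-[4-(benzyloxy)phenyl]prop-2-ynoyl}-4,6-dihydroxyphenyl]-4-methoxybenzoate | COC(=O)c1ccc(OC)c(-c2c(OCc3ccccc3)c(C(=O)C#Cc3ccc(OCc4ccccc4)cc3)c(O)cc2O)c1 | intermediate
25 | methyl 3-{5-(benzyloxy)-2-[4-(benzyloxy)phenyl]-7-hydroxy-4-oxo-4H-chromen-6-yl}-4-methoxybenzoate | COC(=O)c1ccc(OC)c(-c2c(O)cc3oc(-c4ccc(OCc5ccccc5)cc4)cc(=O)c3c2OCc6ccccc6)c1 | intermediate
26 | methyl 3-[5,7-dihydroxy-2-(4-hydroxyphenyl)-4-oxo-4H-chromen-6-yl]-4-methoxybenzoate | COC(=O)c1ccc(OC)c(-c2c(O)cc3oc(-c4ccc(O)cc4)cc(=O)c3c2O)c1 | target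

**Step count**
Total: 12 steps. Longest linear sequence: 11 steps (1 → 3 → 4 → 5 → 12 → 17 → 18 → 19 → 22 → 23 → 25 → 26); step 4 is a one-step branch that supplies 10.

**Steps most likely to fail**

Step 6. The ring opening of 12 is reversible, so the minor aryl-inward vinylketene may drain away by six-electron closure onto ring D (naphthol formation), or the product phenol may be acylated by ketene intermediates, before bimolecular capture by 10 takes place. The fallback sets out from 1 and comes back to the route at 17; it makes the C6–ring D bond by cross-coupling instead of carrying it through the annulation. Miyaura borylation of 1 (B2pin2, PdCl2(dppf), KOAc, dioxane, 80 °C) should give methyl 4-methoxy-3-(4,4,5,5-tetramethyl-1,3,2-dioxaborolan-2-yl)benzoate F1. Phloroglucinol is bis-silylated (i-Pr3SiCl, imidazole, DMF) to 3,5-bis(triisopropylsiloxy)phenol F2. NIS (CH2Cl2, 0 °C) should then iodinate the position next to the free hydroxyl, which is less hindered than the one between the two silyl ethers, to give 2-iodo-3,5-bis(triisopropylsiloxy)phenol F3. Suzuki–Miyaura coupling of F1 with F3 (Pd(OAc)2, SPhos, K3PO4, toluene–H2O, 80 °C) should give 17, and steps 7 to 12 follow unchanged.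

Step 4. With a formate the tetrahedral adduct collapses to an aldehyde-level intermediate, so over-addition of the organolithium reagents, or silylation of the unhindered parent ynolate on carbon, may erode the supply of 10. The fallback sets out from 7 and comes back to the route at 10; it reaches the ynolate by oxidation of an acetylide instead of by ester homologation. Acetylene and n-BuLi in THF at −78 °C give ethynyllithium F4. Lithium tert-butyl peroxide (from anhydrous t-BuOOH and LiN(SiMe3)2) should transfer oxygen to F4 between −78 and −20 °C to give lithium ethynolate 9, and 7 at −78 °C should silylate it on oxygen to 10.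

Step 11. 5-exo closure to the aurone may compete with the 6-endo closure, and the C7 phenoxide freed at the same time lowers the electrophilicity of the ynone, so ring closure may stall. The fallback sets out from 23 and comes back to the route at 25; it fixes the site of C–O bond formation before the phenol is unmasked. Conjugate addition of Et2NH (EtOH, rt) to 23 should give the enaminone methyl 3-[2-(benzyloxy)-3-{3-[4-(benzyloxy)phenyl]-3-(diethylamino)prop-2-enoyl}-4,6-bis(triisopropylsiloxy)phenyl]-4-methoxybenzoate F5 (alkene geometry of no consequence). Bu4NF (THF, 0 °C → rt) then frees the C8a phenoxide, which can only add to the amine-bearing carbon and expel diethylamine, giving 25.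

**Further compounds**
F1 | step 6 | methyl 4-methoxy-3-(4,4,5,5-tetramethyl-1,3,2-dioxaborolan-2-yl)benzoate | COC(=O)c1ccc(OC)c(B2OC(C)(C)C(C)(C)O2)c1
F2 | step 6 | 3,5-bis(triisopropylsiloxy)phenol | Oc1cc(O[Si](C(C)C)(C(C)C)C(C)C)cc(O[Si](C(C)C)(C(C)C)C(C)C)c1
F3 | step 6 | 2-iodo-3,5-bis(triisopropylsiloxy)phenol | Oc1c(I)c(O[Si](C(C)C)(C(C)C)C(C)C)cc(O[Si](C(C)C)(C(C)C)C(C)C)c1
F4 | step 4 | ethynyllithium | [Li]C#C
F5 | step 11 | methyl 3-[2-(benzyloxy)-3-{3-[4-(benzyloxy)phenyl]-3-(diethylamino)prop-2-enoyl}-4,6-bis(triisopropylsiloxy)phenyl]-4-methoxybenzoate | COC(=O)c1ccc(OC)c(-c2c(OCc3ccccc3)c(C(=O)C=C(N(CC)CC)c3ccc(OCc4ccccc4)cc3)c(O[Si](C(C)C)(C(C)C)C(C)C)cc2O[Si](C(C)C)(C(C)C)C(C)C)c1
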